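The earlier runs and the new flask were computed with constants of no real substance.

Per hour and per mole of free catalyst in the litre: that was the unit I reckoned in when you asked for a quick number and bet on second catalyst as the lever.

common to all: substrate 1.5 M

| charge | partner | free catalyst | second catalyst | remark | time |
|---|---|---|---|---|---|
| grey | 1.58 M | 75 mM | 130 mM | run made earlier |  |
| violet | 1.58 M | 75 mM | 260 mM | run made earlier |  |
| ochre | 1.58 M | 75 mM | 400 mM | run made earlier |  |
| teal | 1.2 M | 75 mM | 150 mM | run made earlier |  |
| summer | 1.58 M | 250 mM | 150 mM |  | 25 h |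
| autumn | 1.58 M | 25 mM | 150 mM |  | 25 h |
| dawn | 1.00 M | 75 mM | 500 mM |  | 25 h |
| midnight | 1.58 M | 75 mM | 150 mM |  | 25 h |
| dusk | 0.500 M | 20 mM | 150 mM |  | 25 h |

- grey (time / h: product / %, substrate / %): 6.00: 26.8, 63.3; 12.0: 50.1, 38.7; 20.0: 69.8, 21.1; 25.0: 78.0, 15.6
- violet (time / h: product / %, substrate / %): 6.00: 31.5, 62.4; 12.0: 54.1, 40.3; 20.0: 73.3, 22.0; 25.0: 82.2, 16.3
- ochre (time / h: product / %, substrate / %): 3.00: 16.3, 80.4; 8.00: 41.8, 54.3; 15.0: 64.3, 33.0; 25.0: 81.8, 15.8
- teal (time / h: product / %, substrate / %): 2.00: 5.2, 86.5; 5.00: 18.5, 68.9; 10.0: 40.4, 46.9; 25.0: 68.9, 14.9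

(standard deviation of a reading: 1 percentage point)

- the flasks by amount of product, in percent of the substrate charged, highest first, at 25 h (summer / autumn / dawn / midnight / dusk)
- the same order at 5.0 h (summer / autumn / dawn / midnight / dusk)
- the amount of product, in percent of the substrate charged of the flask you put first, at 25 h
- the amount of product, in percent of the substrate charged of the flask you put last, at 25 h

I followed the fraction of substrate left, not the product made. At 25.0 h the earlier runs held 15.6%, 16.3%, 15.8% and 14.9% of their substrate, though second catalyst ran from 130 mM to 400 mM and partner from 1.2 M to 1.58 M. With a scatter of 1 percentage point, your lever did not show in that loss. Grey gave 0.991 L mol⁻¹ h⁻¹, my feed constant: the natural log of one over the fraction left, per hour and per free catalyst charged. Taking it as first order in free catalyst was a guess, since no run changes that charge.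

The fraction left at 25 h then came to 0.204% in summer, 15.6% in midnight and dawn, 53.8% in autumn and 60.9% in dusk. Each product takes one partner, so partner, where it is the limiting reagent, caps product at 66.7% of the substrate in dawn and 33.3% in dusk. Midnight's ceiling was 84.4% and autumn's 46.2%, so I ranked summer, midnight, dawn, autumn, dusk. Grey's substrate missing from product was 6.4 points; taking that from summer gave me 93.4%, and I put dusk below its cap. At 6.00 h that gap was 9.9 points in grey and 6.1 points in violet, so at 5.0 h I set dawn, with 500 mM of second catalyst, just ahead of midnight.

The forecast read summer > midnight > dawn > autumn > dusk at 25 h and summer > dawn > midnight > autumn > dusk at 5.0 h, with 92% and 25%, on the ground that "The substrate decays first order at about 0.075 /h whatever the partner or second catalyst".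

The flasks gave summer > midnight > dawn > autumn > dusk and summer > dawn > midnight > autumn > dusk, with 95.4% and 26.6%.

    substrate + free catalyst → free catalyst + open intermediate (k = 1.00 L mol⁻¹ h⁻¹)
    second catalyst + open intermediate ⇌ catalyst intermediate (K = 0.210 L mol⁻¹, k = 28.0 L mol⁻¹ h⁻¹)
    partner + catalyst intermediate → second catalyst + product (k = 19.0 L mol⁻¹ h⁻¹)

Summer kept 0.19% of its substrate against my 0.204%, and its open intermediate held 4.30% of the substrate charged. I ran the same reckoning on a neighbour of summer charged with 0.63 M of partner, 0.420 equiv. Its free catalyst is summer's, so I expected 0.204% of substrate left and a cap of 42.0%. It kept 0.19% of its substrate, and partner fell to 0.010% of its charge. Product stood at 42.0%, while open intermediate held 56.3% of the substrate.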